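Late in a run the intermediate is a stage on the way to product, so what a flask holds when read depends on two times, one that fills it and one that drains it.

| setting | north-east | east | north-west | south-west |
|---|---|---|---|---|
| starting material | 12 mM | 12 mM (fed, over 1.25 d) | 12 mM | 12 mM |
| protic impurity | 3.60 mM | 3.60 mM | 3.60 mM | 3.60 mM |
| catalyst | 0.60 mM | 0.60 mM | 0.60 mM | 0.60 mM |
| remark | one stirred flow tank at steady state, fed with the mixture as stated, mean residence time 2.5 d | a stirred flask in which starting material is dosed at a steady rate over 1.25 d without added volume, worked up at 2.5 d | a single well-mixed tank run continuously and read at steady state, 25.0 d in it on average | a closed flask charged with all of it at once and left for 2.5 d |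
| time |  | 2.5 d |  | 2.5 d |

    starting material → intermediate (k1 = 2.6 × 10⁻⁶ s⁻¹)
    starting material + protic impurity → quenched substrate (k2 = 0.0034 M⁻¹ s⁻¹)
    catalyst + intermediate → catalyst + product (k3 = 0.0037 M⁻¹ s⁻¹)
    starting material ⇌ dormant form (K4 = 0.34, k4 = 1.1 × 10⁻⁴ s⁻¹)

- the stated concentrations are those of everything mixed, before any reaction; amounts are the same in each set-up
- the feed brings no volume worth counting
- run time (east): 2.5 d

- the set-up with the highest amount of intermediate at the outlet or at the end, in percent of the starting material put in ("none" if the first two lie within 2 percentage points) (north-east / east / north-west / south-west / none)
- amount of intermediate at the outlet or at the end, in percent of the starting material put in, north-east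
- amount of intermediate at the outlet or at the end, in percent of the starting material put in, east
- amount of intermediate at the outlet or at the end, in percent of the starting material put in, north-west
- amount of intermediate at the outlet or at the end, in percent of the starting material put in, south-west

I turn the constants into times at the charged amounts. The dormant form relaxes with a half-life of 0.444 h, far shorter than the 3.1 d of the making step, so I hold it at equilibrium, and a fraction 0.746 of the reservoir is free starting material. This stretches the filling time to 5.97 d.

At the start the quench uses starting material 4.7 times as fast as the making step, and the protic impurity is its limiting reagent. So I subtract its charge and keep a usable share of 70.0%.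

The catalyst is not consumed, so draining is pseudo-first-order, with a draining time of 5.21 d. Filling time over draining time is 1.15, so I carry one number, the intermediate's clock, the inverse of the mean of the two rates: 5.56 d.

For a flask, my share is:

usable share × (time in flask / filling time) × exp(−time in flask / clock)

For a tank, I divide usable share × (residence time / filling time) by the two tank factors, (one + residence time / filling time) and (one + residence time / draining time). The dosed charge has been in the flask for 1.88 d on average.

south-west: 18.7%

east: 15.7%

north-east: 14.0%

north-west: 9.75%

best: south-west

The forecast names south-west, with 15.3% for north-east, 16.7% for east, 10.2% for north-west and 19.9% for south-west, the last above my figure. Its ground: “anything that keeps starting material concentrated relative to impurity favours the intermediate”.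

The simulation gives south-west, with 15.3% for north-east, 16.7% for east, 10.2% for north-west and 19.9% for south-west.

Now take the south-west flask and read it at 10 d instead. Its time over the clock is 1.80, against 0.449 at the asked time, so the exponential now takes more away while the filling term grows. The same line gives 19.4%. That flask reads 19.2% intermediate, with 9.37% starting material left and 38.2% product.

(The constants used here are those of an exercise.)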